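**Retrosynthetic overview**

1. Numbering: ring C1(=C2)–C3–C4–C5–C6, with C7 the CH2 on C1. The strategy rests on C1: it is the α-carbon of the enoyl unit C7(=O)–C1=C2 (C7 taken back to a thioester) and also the neighbour of carbinol C6, so the ring bond C1–C6 is a Morita–Baylis–Hillman bond.
2. Endgame: the C5 benzoate comes from opening a 4,5-orthobenzoate, the C7 benzoate from reduction of the C7 thioester and acylation; O3 and O6 are carried as silyl ethers.
3. Key disconnection C1–C6: PMe3-catalysed intramolecular Morita–Baylis–Hillman reaction of an acyclic (E)-enethioate aldehyde closes the cyclohexene, the only ring formed, and sets C6.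
4. The acyclic precursor maps onto D-arabinose (sugar C2, C3, C4 become C3, C4, C5; sugar C5 becomes the C6 aldehyde; sugar C1 becomes C2) and a thioester ylide (C1, C7), joined by a Wittig reaction on the 3,4-acetonide lactol.

Key step: step 6

Assumption: S-ethyl (triphenylphosphoranylidene)thioacetate (3) is treated as a purchasable stabilised ylide; if it is not in stock it is two routine operations from bromoacetyl bromide, ethanethiol and PPh3.

**Route**

Step 1
Reactants: 1 D-arabinose
Product: 2 3,4-O-isopropylidene-D-arabinopyranose (lactol; anomeric mixture)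
Conditions: Me2C(OMe)2 (1.3 equiv), TsOH·H2O (cat.), DMF, rt; Et3N quench
Reagents that add atoms: 2,2-dimethoxypropane, COC(C)(C)OC
Why: Acid-catalysed transacetalisation (kinetic acetonide formation) should take the only cis-vicinal diol away from the anomeric centre, O3/O4, leaving the lactol and O2 free and touching no stereocentre.

Step 2
Reactants: 2 3,4-O-isopropylidene-D-arabinopyranose; 3 S-ethyl (triphenylphosphoranylidene)thioacetate
Product: 4 S-ethyl (E)-2,3-dideoxy-5,6-O-isopropylidene-D-arabino-hept-2-enethioate (free 4-OH and 7-OH)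
Conditions: 3 (1.5 equiv), PhCO2H (cat.), toluene, 80 °C
Reagents that add atoms: none
Why: Wittig olefination of the aldehyde tautomer of the lactol with a stabilised ylide should give the (E)-enethioate, and the base-free aprotic medium should keep the released primary hydroxyl from adding back to the acceptor (oxa-Michael).

Step 3
Reactants: 4 diol enethioate
Product: 5 4,7-bis-O-TBS ether of 4
Conditions: TBSOTf (2.5 equiv), 2,6-lutidine, CH2Cl2, −78 → 0 °C
Reagents that add atoms: tert-butyldimethylsilyl trifluoromethanesulfonate, CC(C)(C)[Si](C)(C)OS(=O)(=O)C(F)(F)F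
Why: Silyl triflate with a hindered, non-nucleophilic base is a standard silylation that should cap both hydroxyls quickly without touching the thioester or the acetonide.

Step 4
Reactants: 5 bis-TBS ether
Product: 6 primary alcohol (4-O-TBS retained; future C6–OH free)
Conditions: HF·pyridine, pyridine, THF, 0 °C
Reagents that add atoms: none
Why: Buffered HF·pyridine should cleave the unhindered primary TBS ether much faster than the secondary allylic one (selective desilylation), and the acidic medium disfavours oxa-Michael closure.

Step 5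
Reactants: 6 primary alcohol
Product: 7 (E)-enethioate aldehyde EtS–C7(=O)–C1H=C2H–C3H(OTBS)–C4H(O)–C5H(O)–C6H=O with a cis-4,5-acetonide (D-arabino configuration)
Conditions: Dess–Martin periodinane, CH2Cl2, 0 °C → rt; NaHCO3/Na2S2O3 work-up
Reagents that add atoms: none
Why: Dess–Martin oxidation is non-basic, so the epimerisable α-alkoxy centre C5 should survive, and the thioester sulfur is not oxidised; the aldehyde is used directly.

Step 6
Reactants: 7 (E)-enethioate aldehyde
Product: 8 S-ethyl 6-hydroxy-3-(TBS-oxy)-4,5-(isopropylidenedioxy)cyclohex-1-ene-1-carbothioate (target numbering; acetonide on one face, 3-OTBS and 6-OH on the other)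
Conditions: PMe3 (0.5 equiv), CH2Cl2 (0.02 M), rt
Reagents that add atoms: none
Why: PMe3 adds in conjugate fashion to C2 of the enethioate, the resulting phosphonium thioester enolate attacks the tethered C6 aldehyde through C1 to form the C1–C6 bond, and proton transfer from C1 followed by E1cB loss of PMe3 restores the C1=C2 alkene inside the new ring. This is the phosphine-catalysed intramolecular Morita–Baylis–Hillman cyclisation of ω-formyl enethioates, a known route to five- and six-membered hydroxycycloalkene carboxylates. The cyclohexene closes in a 6-(enolexo)-exo-trig aldol mode, and the cis-4,5-acetonide holds the two chain ends gauche and so pre-folds the tether. The one new stereocentre, C6, is controlled by the C5 acetal oxygen: in the chair-like transition state the Cornforth arrangement (C=O anti to C5–O) places the new hydroxyl trans to O5, on the ring face away from the dioxolane. The aldol step is reversible ahead of the slower proton transfer, so the more stable trans aldolate should also be the one carried forward, and kinetic and thermodynamic bias point the same way. The step needs facial selectivity at C6 and no epimerisation at C5; the neutral conditions, the high electrophilicity of the thioester toward the phosphine and high dilution (against intermolecular Rauhut–Currier or aldol coupling) are what secure them, and C3, C4 and C5 are not touched.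

Step 7
Reactants: 8 cyclohexenol thioester
Product: 9 3,6-bis-O-TBS thioester (6-O-TBS ether of 8)
Conditions: TBSOTf, 2,6-lutidine, CH2Cl2, −78 → 0 °C
Reagents that add atoms: tert-butyldimethylsilyl trifluoromethanesulfonate, CC(C)(C)[Si](C)(C)OS(=O)(=O)C(F)(F)F
Why: Silyl triflate silylation should cap the hindered allylic C6 hydroxyl, so that O6 is distinguished from the O7 hydroxyl made in the next step.

Step 8
Reactants: 9 bis-TBS thioester
Product: 11 C7 allylic alcohol (3,6-bis-O-TBS-4,5-O-isopropylidene cyclohexenylmethanol), via enal 10 (not isolated)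
Conditions: i-Bu2AlH (3.5 equiv), CH2Cl2, −78 → −20 °C; aq. potassium sodium tartrate
Reagents that add atoms: none
Why: i-Bu2AlH reduces the thioester by 1,2-hydride delivery to the enal (thiolate leaves readily) and then to the allylic alcohol, while silyl ethers and the acetonide are inert to it.

Step 9
Reactants: 11 allylic alcohol
Product: 12 C7 benzoate (3,6-bis-O-TBS, 4,5-acetonide)
Conditions: BzCl, pyridine, DMAP (cat.), CH2Cl2, 0 °C
Reagents that add atoms: benzoyl chloride, O=C(Cl)c1ccccc1
Why: Standard acylation of the only free hydroxyl, a primary allylic alcohol.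

Step 10
Reactants: 12 C7 benzoate acetonide
Product: 13 4,5-diol (7-O-benzoyl, 3,6-bis-O-TBS)
Conditions: TFA/H2O (9:1), CH2Cl2, 0 °C, quenched at full conversion
Reagents that add atoms: none
Why: Acid-catalysed acetal hydrolysis proceeds through an unhindered oxocarbenium ion, whereas the two secondary TBS ethers need water to attack crowded silicon, so the acetonide should go first; the benzoate is stable.

Step 11
Reactants: 13 4,5-diol
Product: 15 5-O-benzoate 4-alcohol (7-O-benzoyl, 3,6-bis-O-TBS), via cyclic 4,5-orthobenzoate 14 (not isolated)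
Conditions: PhC(OMe)3, CSA (cat.), CH2Cl2, rt; then AcOH/H2O (4:1), rt
Reagents that add atoms: trimethyl orthobenzoate, COC(OC)(OC)c1ccccc1; water, O
Why: Orthoester exchange on the cis-diol followed by mild acid hydrolysis gives the ester on the axial oxygen (regioselective orthoester opening), and O5 should be the axial one because A(1,2) strain with the C1–CH2OBz group holds the 6-OTBS pseudoaxial and O5 is trans to it; no stereocentre is changed.

Step 12
Reactants: 15 bis-TBS dibenzoate
Product: 16 [(3R,4S,5R,6S)-5-(benzoyloxy)-3,4,6-trihydroxycyclohex-1-en-1-yl]methyl benzoate (target)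
Conditions: 48% aq. HF, MeCN, 0 °C → rt (polypropylene vessel)
Reagents that add atoms: none
Why: Acidic fluoride desilylation should remove both secondary TBS ethers while avoiding the base-induced benzoyl migration (O5→O4/O6, O7→O6) that basic fluoride sources would invite.

**Compound list**

1 | D-arabinose | O=C[C@@H](O)[C@H](O)[C@H](O)CO | starting material
2 | 3,4-O-isopropylidene-D-arabinopyranose (anomeric centre left open, mutarotating lactol) | OC1[C@@H](O)[C@@H]2OC(C)(C)O[C@@H]2CO1 | intermediate
3 | S-ethyl (triphenylphosphoranylidene)thioacetate | CCSC(=O)C=P(c1ccccc1)(c1ccccc1)c1ccccc1 | starting material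
4 | S-ethyl (E)-2,3-dideoxy-5,6-O-isopropylidene-D-arabino-hept-2-enethioate | CCSC(=O)/C=C/[C@@H](O)[C@@H]1OC(C)(C)O[C@@H]1CO | intermediate
5 | 4,7-bis-O-TBS ether of 4 | CCSC(=O)/C=C/[C@@H](O[Si](C)(C)C(C)(C)C)[C@@H]1OC(C)(C)O[C@@H]1CO[Si](C)(C)C(C)(C)C | intermediate
6 | 4-O-TBS ether of 4 with free primary 7-OH | CCSC(=O)/C=C/[C@@H](O[Si](C)(C)C(C)(C)C)[C@@H]1OC(C)(C)O[C@@H]1CO | intermediate
7 | (E)-enethioate aldehyde (C7-oxidised 6; 3-OTBS, cis-4,5-acetonide, C6 aldehyde in target numbering) | CCSC(=O)/C=C/[C@@H](O[Si](C)(C)C(C)(C)C)[C@@H]1OC(C)(C)O[C@@H]1C=O | intermediate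
8 | S-ethyl 6-hydroxy-3-(TBS-oxy)-4,5-(isopropylidenedioxy)cyclohex-1-ene-1-carbothioate (3-OTBS and 6-OH trans to the acetonide) | CCSC(=O)C1=C[C@@H](O[Si](C)(C)C(C)(C)C)[C@@H]2OC(C)(C)O[C@@H]2[C@H]1O | intermediate
9 | 6-O-TBS ether of 8 | CCSC(=O)C1=C[C@@H](O[Si](C)(C)C(C)(C)C)[C@@H]2OC(C)(C)O[C@@H]2[C@H]1O[Si](C)(C)C(C)(C)C | intermediate
10 | enal (C7 aldehyde; 3,6-bis-O-TBS, 4,5-acetonide) | O=CC1=C[C@@H](O[Si](C)(C)C(C)(C)C)[C@@H]2OC(C)(C)O[C@@H]2[C@H]1O[Si](C)(C)C(C)(C)C | intermediate
11 | C7 allylic alcohol (3,6-bis-O-TBS, 4,5-acetonide) | OCC1=C[C@@H](O[Si](C)(C)C(C)(C)C)[C@@H]2OC(C)(C)O[C@@H]2[C@H]1O[Si](C)(C)C(C)(C)C | intermediate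
12 | C7 benzoate (3,6-bis-O-TBS, 4,5-acetonide) | O=C(OCC1=C[C@@H](O[Si](C)(C)C(C)(C)C)[C@@H]2OC(C)(C)O[C@@H]2[C@H]1O[Si](C)(C)C(C)(C)C)c1ccccc1 | intermediate
13 | 4,5-diol (7-O-benzoyl, 3,6-bis-O-TBS) | O=C(OCC1=C[C@@H](O[Si](C)(C)C(C)(C)C)[C@H](O)[C@H](O)[C@H]1O[Si](C)(C)C(C)(C)C)c1ccccc1 | intermediate
14 | cyclic 4,5-orthobenzoate of 13 (2-methoxy-2-phenyl-1,3-dioxolane; both epimers at the ortho carbon) | O=C(OCC1=C[C@@H](O[Si](C)(C)C(C)(C)C)[C@@H]2OC(OC)(c3ccccc3)O[C@@H]2[C@H]1O[Si](C)(C)C(C)(C)C)c1ccccc1 | intermediate
15 | 5-O-benzoate 4-alcohol (7-O-benzoyl, 3,6-bis-O-TBS) | O=C(OCC1=C[C@@H](O[Si](C)(C)C(C)(C)C)[C@H](O)[C@H](OC(=O)c2ccccc2)[C@H]1O[Si](C)(C)C(C)(C)C)c1ccccc1 | intermediate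
16 | [(3R,4S,5R,6S)-5-(benzoyloxy)-3,4,6-trihydroxycyclohex-1-en-1-yl]methyl benzoate | O=C(OCC1=C[C@@H](O)[C@H](O)[C@H](OC(=O)c2ccccc2)[C@H]1O)c1ccccc1 | target

**Summary**

Total step count: 12. Longest linear sequence: 12 steps (1 → 16).

**Steps most likely to fail**

Step 6 (ring closure). Turnover of the phosphonium aldolate (proton transfer and phosphine loss) may be slow. That would let intermolecular Rauhut–Currier or aldol coupling, enolisation of the aldehyde with epimerisation at C5, or attack on the wrong aldehyde face compete. The fallback is a stoichiometric two-stage surrogate of the same bond formation, setting out from 7. PhSeLi (from PhSeSePh and n-BuLi) in THF at −78 °C should add to C2, and the lithium enolate should close onto the C6 aldehyde at low temperature, giving the 2-phenylselanyl aldol adduct F1. Oxidation with H2O2/pyridine in CH2Cl2 at 0 °C would give the selenoxide F2. Its syn-elimination should go toward C1, since selenoxides avoid eliminating toward an oxygen-bearing carbon such as C3. This restores the C1=C2 alkene and returns to the route at 8.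

Step 11 (orthobenzoate opening). The hemiorthoester may collapse toward the O4 ester if the ring reacts through the other half-chair, or the benzoyl group may migrate from O5 to O4 during work-up. The fallback sets out from 13 and uses the complementary regiochemical rule. Bu2SnO in toluene at reflux with removal of water should give the 4,5-O-dibutylstannylene acetal F3. BzCl at 0 °C → rt then acylates the equatorial oxygen of a tin acetal, which is O5 in exactly the conformer in which the orthoester route fails. The fallback returns to the route at 15.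

Step 10 (acetonide hydrolysis). One or both allylic silyl ethers may be lost, or silicon may migrate onto the freed hydroxyls, before the acetal is fully hydrolysed. The fallback sets out from 12 and removes everything instead of seeking selectivity. TFA/H2O (4:1) at rt should cleave the acetonide and both TBS ethers to give the 7-O-benzoyl tetraol F4. With PhC(OMe)3 (1.1 equiv) and CSA in MeCN, only the cis pair O4/O5 can form a five-membered cyclic orthoester, the tetraol 4,5-orthobenzoate F5. AcOH/H2O should then open it to the axial O5 benzoate, which is the target, so the fallback returns to the route at 16.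

**Further compounds**

F1 | step 6 | S-ethyl 6-hydroxy-2-(phenylselanyl)-3-(TBS-oxy)-4,5-(isopropylidenedioxy)cyclohexane-1-carbothioate (C1 and C2 configuration open) | CCSC(=O)C1C([Se]c2ccccc2)[C@@H](O[Si](C)(C)C(C)(C)C)[C@@H]2OC(C)(C)O[C@@H]2[C@H]1O
F2 | step 6 | selenoxide of F1 | CCSC(=O)C1C([Se](=O)c2ccccc2)[C@@H](O[Si](C)(C)C(C)(C)C)[C@@H]2OC(C)(C)O[C@@H]2[C@H]1O
F3 | step 11 | 4,5-O-dibutylstannylene acetal of 13 | O=C(OCC1=C[C@@H](O[Si](C)(C)C(C)(C)C)[C@@H]2O[Sn](CCCC)(CCCC)O[C@@H]2[C@H]1O[Si](C)(C)C(C)(C)C)c1ccccc1
F4 | step 10 | (3,4,5,6-tetrahydroxycyclohex-1-en-1-yl)methyl benzoate, configuration as in 16 | O=C(OCC1=C[C@@H](O)[C@H](O)[C@H](O)[C@H]1O)c1ccccc1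
F5 | step 10 | cyclic 4,5-orthobenzoate of F4 | O=C(OCC1=C[C@@H](O)[C@@H]2OC(OC)(c3ccccc3)O[C@@H]2[C@H]1O)c1ccccc1
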